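**Retrosynthetic overview**
- The last bond made is C17–O: allylic hydroxylation of the C8 methyl group of the ent-labda-7,13-dienyl ester.
- Rings A and B are formed in one cascade (ring A first, then ring B) by an enantioselective proton-initiated bicyclization of the open-chain geranylgeranyl ester; this sets C5, C9 and C10.
- The fragment union is the C15–O ester bond: O-alkylation of unprotected 30-hydroxytriacontanoic acid with geranylgeranyl bromide.
- The C30 hydroxy acid comes from two C15 halves, both made from 15-pentadecanolide, joined by a copper-catalysed Grignard/alkyl bromide coupling.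

Assumption: the acyl chain is read as 30-hydroxytriacontanoyl (29 CH2), the decalin as the ent-labdane series (5R,9S,10R in the target), and the (R,R) antipode of the chiral acid is taken as the one giving this series (the mirror-image catalyst is used if a pilot run shows the opposite sense).

**Step 1**
Reactants: 1 15-pentadecanolide
Product: 2 15-bromopentadecanoic acid
Conditions: HBr (33% in AcOH), conc. H2SO4 (cat.), 80 °C
Reagents that add atoms: hydrogen bromide, Br
Why: Acid-mediated alkyl–oxygen cleavage of the lactone, bromide displacing the protonated ester oxygen at the primary C15 carbon (SN2) and freeing the carboxylic acid.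

**Step 2**
Reactants: 2 15-bromopentadecanoic acid
Product: 3 15-bromopentadecan-1-ol
Conditions: BH3·THF (1.2 equiv), THF, 0 °C → rt
Reagents that add atoms: none
Why: Chemoselective borane reduction of a free carboxylic acid through its acyloxyborane, which leaves a primary alkyl bromide untouched.

**Step 3**
Reactants: 3 15-bromopentadecan-1-ol
Product: 4 2-[(15-bromopentadecyl)oxy]oxane (THP ether)
Conditions: 3,4-dihydro-2H-pyran (1.5 equiv), PPTS (5 mol%), CH2Cl2, rt
Reagents that add atoms: 3,4-dihydro-2H-pyran, C1=COCCC1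
Why: Acid-catalysed tetrahydropyranylation masks the hydroxyl for the Grignard step; the racemic acetal carbon is removed again in step 4.

**Step 4**
Reactants: 4 2-[(15-bromopentadecyl)oxy]oxane; 2 15-bromopentadecanoic acid
Product: 7 30-hydroxytriacontanoic acid, via Grignard reagent 5 (not isolated), via THP-protected acid 6 (not isolated)
Conditions: 4, Mg, THF, 45 °C; added to 2 + MeMgCl (1.0 equiv), THF, −20 °C, Li2CuCl4 (3 mol%), −20 °C → rt; then 2 M HCl, THF, 50 °C
Reagents that add atoms: none
Why: Kochi-type copper-catalysed sp3–sp3 cross-coupling of an alkyl Grignard reagent with a primary alkyl bromide, the bromo acid being shielded as its chloromagnesium carboxylate, followed by acid hydrolysis of the THP acetal.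

**Step 5**
Reactants: 8 (2E,6E,10E)-geranylgeraniol
Product: 9 (2E,6E,10E)-geranylgeranyl bromide
Conditions: PBr3 (0.4 equiv), Et2O, −10 °C, 30 min; used crude
Reagents that add atoms: phosphorus tribromide, BrP(Br)Br
Why: SN2 bromination of the primary allylic alcohol through its phosphite ester at low temperature keeps all E alkenes and gives no allylic transposition.

**Step 6**
Reactants: 7 30-hydroxytriacontanoic acid; 9 (2E,6E,10E)-geranylgeranyl bromide
Product: 10 (2E,6E,10E)-geranylgeranyl 30-hydroxytriacontanoate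
Conditions: 7, Cs2CO3 (0.6 equiv), DMF/THF 1:1, 50 °C; then 9 (1.2 equiv), 50 °C → rt
Reagents that add atoms: none
Why: Carboxylate O-alkylation (SN2 at the primary allylic bromide) forms the C15–O ester bond; the caesium carboxylate far outcompetes the neutral primary hydroxyl, so neither OH needs protection and the 2E geometry is untouched.

**Step 7**
Reactants: 10 (2E,6E,10E)-geranylgeranyl 30-hydroxytriacontanoate
Product: 11 ent-labda-7,13E-dien-15-yl 30-hydroxytriacontanoate (5R,9R,10R)
Conditions: (R,R)-IDPi acid [(R)-3,3'-Ar2-BINOL-P(=NTf)]2NH, Ar = 3,5-(CF3)2C6H3 (5 mol%), (CF3)3COH/CHCl3 2:1, 0.02 M, −25 °C, 72 h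
Reagents that add atoms: none
Why: Proposed new method: the confined chiral imidodiphosphorimidate acid protonates the terminal 14,15-alkene inside its pocket and the E,E-triene folds chair–chair so that the C4–C5 and C9–C10 bonds form anti across each alkene (Stork–Eschenmoser), setting C5, C9 and C10 as the trans-decalin with equatorial side chain in the sense fixed by the catalyst antipode, while the acyloxy-deactivated 2,3-alkene does not add and the counter-anion removes the axial C7–H (E1) to give the 7-ene and regenerate the acid; the closest known reaction type is the chiral Brønsted acid (IDPi or Lewis-acid-assisted BINOL) catalysed enantioselective bicyclization of homofarnesol-type trienes terminated by an oxygen nucleophile, here extended to E1 termination on a tetraene ester.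

**Step 8**
Reactants: 11 ent-labda-7,13E-dien-15-yl 30-hydroxytriacontanoate
Product: 12 ent-17-hydroxylabda-7,13E-dien-15-yl 30-hydroxytriacontanoate (target, 5R,9S,10R)
Conditions: SeO2 (0.2 equiv), t-BuOOH (3 equiv, 5.5 M in decane), salicylic acid (10 mol%), CH2Cl2, rt
Reagents that add atoms: selenium dioxide, O=[Se]=O (oxygen carrier); tert-butyl hydroperoxide, CC(C)(C)OO (stoichiometric oxygen source)
Why: Riley-type allylic hydroxylation (ene reaction at C7, then 2,3-sigmatropic shift) delivers oxygen to the E-methyl C17 of the only electron-rich trisubstituted alkene and returns the double bond to C7–C8; the 13-alkene is deactivated by its allylic acyloxy group and no stereocentre is touched.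

**Compound list**
1 | 15-pentadecanolide (oxacyclohexadecan-2-one) | O=C1CCCCCCCCCCCCCCO1 | starting material
2 | 15-bromopentadecanoic acid | OC(=O)CCCCCCCCCCCCCCBr | intermediate
3 | 15-bromopentadecan-1-ol | OCCCCCCCCCCCCCCCBr | intermediate
4 | 2-[(15-bromopentadecyl)oxy]oxane (THP ether, racemic acetal carbon) | BrCCCCCCCCCCCCCCCOC1CCCCO1 | intermediate
5 | [15-(oxan-2-yloxy)pentadecyl]magnesium bromide | Br[Mg]CCCCCCCCCCCCCCCOC1CCCCO1 | intermediate (not isolated)
6 | 30-(oxan-2-yloxy)triacontanoic acid | OC(=O)CCCCCCCCCCCCCCCCCCCCCCCCCCCCCOC1CCCCO1 | intermediate (not isolated)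
7 | 30-hydroxytriacontanoic acid | OC(=O)CCCCCCCCCCCCCCCCCCCCCCCCCCCCCO | intermediate
8 | (2E,6E,10E)-geranylgeraniol, (2E,6E,10E)-3,7,11,15-tetramethylhexadeca-2,6,10,14-tetraen-1-ol | C/C(=C\CO)CC/C=C(\C)CC/C=C(\C)CCC=C(C)C | starting material
9 | (2E,6E,10E)-geranylgeranyl bromide | C/C(=C\CBr)CC/C=C(\C)CC/C=C(\C)CCC=C(C)C | intermediate
10 | (2E,6E,10E)-geranylgeranyl 30-hydroxytriacontanoate | C/C(=C\COC(=O)CCCCCCCCCCCCCCCCCCCCCCCCCCCCCO)CC/C=C(\C)CC/C=C(\C)CCC=C(C)C | intermediate
11 | ent-labda-7,13E-dien-15-yl 30-hydroxytriacontanoate; (2E)-3-methyl-5-[(1R,4aR,8aR)-2,5,5,8a-tetramethyl-1,4,4a,5,6,7,8,8a-octahydronaphthalen-1-yl]pent-2-en-1-yl ester (5R,9R,10R) | C/C(=C\COC(=O)CCCCCCCCCCCCCCCCCCCCCCCCCCCCCO)CC[C@@H]1C(C)=CC[C@@H]2C(C)(C)CCC[C@@]12C | intermediate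
12 | ent-17-hydroxylabda-7,13E-dien-15-yl 30-hydroxytriacontanoate; (2E)-5-[(1S,4aR,8aR)-2-(hydroxymethyl)-5,5,8a-trimethyl-1,4,4a,5,6,7,8,8a-octahydronaphthalen-1-yl]-3-methylpent-2-en-1-yl ester (5R,9S,10R; same spatial arrangement as 11, the C9 descriptor changes only through CIP priority) | C/C(=C\COC(=O)CCCCCCCCCCCCCCCCCCCCCCCCCCCCCO)CC[C@@H]1C(CO)=CC[C@@H]2C(C)(C)CCC[C@@]12C | target

**Step count**
Total: 8 steps. Longest linear sequence: 7 steps (1, 2, 3, 4, 6, 7, 8); step 5 is a one-step side branch.

**Three steps most likely to fail**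

Step 7 (the proposed new bicyclization). The risks are over-cyclization to a tricycle, 8(17)- or 8,9-alkene isomers, low enantioselectivity, and poor solubility of the C50 ester in the cold fluorinated medium. The fallback uses known chemistry, sets out from 9 and comes back at 11. Compound 9 and tris(tetrabutylammonium) hydrogen diphosphate in MeCN, followed by ammonium ion exchange, give geranylgeranyl diphosphate F1. Recombinant ent-copalyl diphosphate synthase (the class 2 diterpene cyclase of gibberellin biosynthesis; MgCl2, pH 7.5 buffer, 30 °C) cyclizes it to ent-copalyl diphosphate F2, which has the same decalin configuration but an 8(17)-exocyclic alkene. Alkaline phosphatase gives ent-copalol F3, and PBr3 in Et2O gives ent-copalyl bromide F4. Acid 7 and Cs2CO3 in DMF/THF give ent-labda-8(17),13E-dien-15-yl 30-hydroxytriacontanoate F5. Cobalt-hydride hydrogen-atom-transfer isomerization ((salen)CoCl with salen = N,N'-bis(3,5-di-tert-butylsalicylidene)-1,2-cyclohexanediamine dianion, 3 mol%; PhSiH3 6 mol%; benzene, rt) then moves the exocyclic alkene one position into ring B to give 11. Any 8,9-ene isomer is removed on AgNO3-impregnated silica.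

Step 8 (allylic hydroxylation). The risks are over-oxidation to the 17-aldehyde and competing oxidation at C6, C9 or the side-chain alkene. The fallback sets out from 11 and comes back at 12. mCPBA (1.05 equiv, NaHCO3, CH2Cl2, −20 °C) epoxidizes the electron-richer ring alkene from the face anti to the C10 methyl, giving the 7,8-epoxy-ent-labd-13E-en-15-yl ester F6. TMSOTf/2,6-lutidine (toluene, −78 °C) opens it at the tertiary C8 and removes a C17 proton, giving the bis(trimethylsilyl) ether of the 7-hydroxy-8(17)-ene ester F7. 1 M HCl in THF gives the 7-hydroxy-ent-labda-8(17),13E-dien-15-yl ester F8. Ph3SiOReO3 (2 mol%, Et2O, 0 °C) 1,3-transposes the secondary allylic alcohol to the primary one and gives 12.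

Step 4 (copper-catalysed C15 + C15 coupling). The risks are Wurtz homocoupling, reduction of the Grignard reagent and poor solubility of the chloromagnesium carboxylate. The fallback sets out from 1 and 2 and comes back at 7. PPh3 (MeCN, reflux) converts 2 into (14-carboxytetradecyl)triphenylphosphonium bromide F9. DIBAL-H (toluene, −78 °C) reduces 1 to 15-hydroxypentadecanal F10. The carboxylate ylide from F9 (NaHMDS, THF, used in 2.5-fold excess as in chain extensions of unprotected lactols) and F10 give (15Z)-30-hydroxytriacont-15-enoic acid F11. H2 over Pd/C (THF/EtOAc, 50 °C) gives 7.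

**Further compounds**
F1 | step 7 | (2E,6E,10E)-geranylgeranyl diphosphate (free-acid form; handled as the tris-ammonium salt) | C/C(=C\COP(=O)(O)OP(=O)(O)O)CC/C=C(\C)CC/C=C(\C)CCC=C(C)C
F2 | step 7 | ent-copalyl diphosphate, (5R,9R,10R)-labda-8(17),13E-dien-15-yl diphosphate | C/C(=C\COP(=O)(O)OP(=O)(O)O)CC[C@@H]1C(=C)CC[C@@H]2C(C)(C)CCC[C@@]12C
F3 | step 7 | ent-copalol, (5R,9R,10R)-labda-8(17),13E-dien-15-ol | C/C(=C\CO)CC[C@@H]1C(=C)CC[C@@H]2C(C)(C)CCC[C@@]12C
F4 | step 7 | ent-copalyl bromide | C/C(=C\CBr)CC[C@@H]1C(=C)CC[C@@H]2C(C)(C)CCC[C@@]12C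
F5 | step 7 | ent-labda-8(17),13E-dien-15-yl 30-hydroxytriacontanoate | C/C(=C\COC(=O)CCCCCCCCCCCCCCCCCCCCCCCCCCCCCO)CC[C@@H]1C(=C)CC[C@@H]2C(C)(C)CCC[C@@]12C
F6 | step 8 | 7,8-epoxy-ent-labd-13E-en-15-yl 30-hydroxytriacontanoate (epoxide anti to the C10 methyl) | C/C(=C\COC(=O)CCCCCCCCCCCCCCCCCCCCCCCCCCCCCO)CC[C@@H]1[C@@]2(C)O[C@H]2C[C@@H]3C(C)(C)CCC[C@@]13C
F7 | step 8 | 7-(trimethylsilyloxy)-ent-labda-8(17),13E-dien-15-yl 30-(trimethylsilyloxy)triacontanoate | C/C(=C\COC(=O)CCCCCCCCCCCCCCCCCCCCCCCCCCCCCO[Si](C)(C)C)CC[C@@H]1C(=C)[C@@H](O[Si](C)(C)C)C[C@@H]2C(C)(C)CCC[C@@]12C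
F8 | step 8 | (7S)-7-hydroxy-ent-labda-8(17),13E-dien-15-yl 30-hydroxytriacontanoate (7-OH axial, anti to the C10 methyl) | C/C(=C\COC(=O)CCCCCCCCCCCCCCCCCCCCCCCCCCCCCO)CC[C@@H]1C(=C)[C@@H](O)C[C@@H]2C(C)(C)CCC[C@@]12C
F9 | step 4 | (14-carboxytetradecyl)triphenylphosphonium bromide | OC(=O)CCCCCCCCCCCCCC[P+](c1ccccc1)(c1ccccc1)c1ccccc1.[Br-]
F10 | step 4 | 15-hydroxypentadecanal | O=CCCCCCCCCCCCCCCO
F11 | step 4 | (15Z)-30-hydroxytriacont-15-enoic acid | OC(=O)CCCCCCCCCCCCC/C=C\CCCCCCCCCCCCCCO
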